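Everything rests on opening the hydroxylated cyclohexene ring A at C1–C2 and C5–C6. Its C3 carbinol and C6, the carbon carrying the C7≡C8 alkyne, are 1,4-related, so C6 is treated as a latent ketone and masked as a nitro group. The key step is then an amine-catalysed formal Diels–Alder reaction: the dienamine of (E)-pent-3-en-2-one (C2–C5 and the C5 methyl) and 2-methyl-1-nitropropene (C6, C1 and its gem-dimethyl group) give (5R)-3,3,5-trimethyl-4-nitrocyclohexanone in one operation. The C5 methyl centre relays its configuration to C3 and is then erased (Nef reaction, enol triflate, Sonogashira coupling). Two Wittig olefinations with a C10 dialdehyde and an (R)-α-ionone-derived salt complete the polyene.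

Key step: step 1

Remark: atom numbers in the discussion are carotenoid numbers (ring A: C1 gem-dimethyl carbon, C2, C3 carbinol, C4, C5 methyl-bearing, C6 alkyne-bearing; primed numbers for the ε half); compound names carry their own locants.
Remark: 2, 12, 16 (enantiomerically enriched) and 19 are taken as purchasable; the quinine-derived amine is assumed to expose the Re face of the iminium β-carbon (C5) in step 1, giving (5R)-5, and its quinidine-derived pseudo-enantiomer would be used without other change if the sense proves opposite.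

Step 1
Reactants: 1 (E)-pent-3-en-2-one; 2 2-methyl-1-nitroprop-1-ene
Product: 5 (5R)-3,3,5-trimethyl-4-nitrocyclohexan-1-one (epimers at the nitro carbon), via dienamine 3 (not isolated), via iminium nitronate 4 (not isolated)
Conditions: 9-amino-9-deoxy-epi-quinine (20 mol %), 2-fluorobenzoic acid (40 mol %), 1 (2 equiv), toluene, 40 °C
Reagents that add atoms: none
Why: Organocatalytic formal Diels–Alder reaction (dienamine/iminium double Michael cascade), the closest known reaction type being the chiral primary-amine-catalysed [4+2] union of enones with β-monosubstituted nitroalkenes, here stretched to a β,β-dimethyl nitroalkene: the amine condenses with 1 and the iminium ion loses a methyl proton to give dienamine 3, whose CH2 terminus (C2) adds to the only electrophilic carbon of 2 (the CMe2 carbon, C1) to give iminium nitronate 4, and the nitronate carbon (C6) then adds to the iminium β-carbon (C5) before hydrolysis releases 5 and the amine. The ring is closed in a 6-endo-trig nitro-Michael addition. The only stereocentre that matters, C5, is set in this ring closure by the catalyst, whose quinoline–quinuclidinium framework and carboxylate counter-ion cover one face of the (E)-iminium ion so that C6 should arrive on the Re face of C5; the nitro-bearing centre forms as an epimerisable mixture and is erased in step 5. The step needs dienamine formation at the methyl group and not at the γ-methyl group, which only the cross-conjugated dienamine can convert into a six-membered ring, and it needs bond formation at the hindered CMe2 carbon, which the polarity of the nitroalkene dictates and which the acid co-catalyst (against base-induced deconjugation of 2) and the excess of 1 support. Because the nitro group makes C6 nucleophilic where the later ketone would be electrophilic, the dissonant 1,4-relationship C3/C6 is bridged with both ring bonds in one flask.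

Step 2
Reactants: 5 (5R)-3,3,5-trimethyl-4-nitrocyclohexan-1-one
Product: 6 (1R,5R)-3,3,5-trimethyl-4-nitrocyclohexan-1-ol (epimers at the nitro carbon)
Conditions: LiBH(s-Bu)3 (L-Selectride, 2.5 equiv), THF, −78 °C; aq. NH4Cl
Reagents that add atoms: none
Why: Diastereoselective ketone reduction with a bulky trialkylborohydride, in which the axial methyl group of the gem-dimethyl carbon (C1) blocks the axial trajectory so that hydride should arrive equatorially and give the axial alcohol trans to the equatorial C5 methyl group, fixing the carbinol centre (C3) as R by 1,3-relay.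

Step 3
Reactants: 6 (1R,5R)-3,3,5-trimethyl-4-nitrocyclohexan-1-ol
Product: 7 tert-butyldimethyl{[(1R,5R)-3,3,5-trimethyl-4-nitrocyclohexyl]oxy}silane
Conditions: TBSCl, imidazole, DMF, rt
Reagents that add atoms: tert-butyldimethylsilyl chloride, CC(C)(C)[Si](C)(C)Cl
Why: Silyl ether protection of the secondary alcohol, so that the hydroxyl group survives the enolate and triflation chemistry that follows.

Step 4
Reactants: 7 tert-butyldimethyl{[(1R,5R)-3,3,5-trimethyl-4-nitrocyclohexyl]oxy}silane
Product: 9 (4R,6R)-4-[(tert-butyldimethylsilyl)oxy]-2,2,6-trimethylcyclohexan-1-one, via sodium nitronate 8 (not isolated)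
Conditions: NaOMe, MeOH, 0 °C to rt; then O3, MeOH/CH2Cl2, −78 °C; N2 purge
Reagents that add atoms: ozone, [O-][O+]=O
Why: Oxidative Nef reaction, in which ozone cleaves the C=N bond of the nitronate to the ketone without acid, so the silyl ether and the carbinol centre are untouched, and any epimerisation next to the new carbonyl is harmless because that centre is erased in step 5.

Step 5
Reactants: 9 (4R,6R)-4-[(tert-butyldimethylsilyl)oxy]-2,2,6-trimethylcyclohexan-1-one
Product: 11 (4R)-4-[(tert-butyldimethylsilyl)oxy]-2,6,6-trimethylcyclohex-1-en-1-yl trifluoromethanesulfonate, via lithium enolate 10 (not isolated)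
Conditions: LiN(i-Pr)2, THF, −78 °C; PhNTf2, −78 to 0 °C
Reagents that add atoms: N-phenylbis(trifluoromethanesulfonimide), O=S(=O)(N(c1ccccc1)S(=O)(=O)C(F)(F)F)C(F)(F)F
Why: Regiospecific enol triflate formation, since the ketone has a single α-hydrogen and deprotonation with O-sulfonylation can therefore give only the tetrasubstituted C5=C6 enol triflate.

Step 6
Reactants: 11 (4R)-4-[(tert-butyldimethylsilyl)oxy]-2,6,6-trimethylcyclohex-1-en-1-yl trifluoromethanesulfonate; 12 (2E)-3-methylpent-2-en-4-yn-1-ol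
Product: 13 (2E)-5-{(4R)-4-[(tert-butyldimethylsilyl)oxy]-2,6,6-trimethylcyclohex-1-en-1-yl}-3-methylpent-2-en-4-yn-1-ol
Conditions: Pd(PPh3)4 (5 mol %), CuI (10 mol %), i-Pr2NH, DMF, rt to 50 °C
Reagents that add atoms: none
Why: Sonogashira coupling of an enol triflate with a terminal alkyne, which should form the C6–C7 bond with the C7≡C8 triple bond in place and leave the E geometry of C9=C10 as bought.

Step 7
Reactants: 13 (2E)-5-{(4R)-4-[(tert-butyldimethylsilyl)oxy]-2,6,6-trimethylcyclohex-1-en-1-yl}-3-methylpent-2-en-4-yn-1-ol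
Product: 14 (1R)-4-[(3E)-5-hydroxy-3-methylpent-3-en-1-yn-1-yl]-3,5,5-trimethylcyclohex-3-en-1-ol
Conditions: Bu4NF, THF, 0 °C to rt
Reagents that add atoms: none
Why: Fluoride-mediated cleavage of the silyl ether, which does not involve the stereocentre or the enyne.

Step 8
Reactants: 14 (1R)-4-[(3E)-5-hydroxy-3-methylpent-3-en-1-yn-1-yl]-3,5,5-trimethylcyclohex-3-en-1-ol
Product: 15 {(2E)-5-[(4R)-4-hydroxy-2,6,6-trimethylcyclohex-1-en-1-yl]-3-methylpent-2-en-4-yn-1-yl}triphenylphosphonium bromide
Conditions: PPh3·HBr, MeOH, rt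
Reagents that add atoms: triphenylphosphine hydrobromide, [Br-].[PH+](c1ccccc1)(c1ccccc1)c1ccccc1
Why: Phosphonium salt formation from a primary allylic alcohol with triphenylphosphine hydrobromide (SN1-type substitution through the allylic cation), in which the secondary homoallylic hydroxyl group does not ionise and stays free.

Step 9
Reactants: 16 (R)-α-ionone [(3E)-4-[(1R)-2,6,6-trimethylcyclohex-2-en-1-yl]but-3-en-2-one]
Product: 17 (1E)-3-methyl-1-[(1R)-2,6,6-trimethylcyclohex-2-en-1-yl]penta-1,4-dien-3-ol (epimers at the carbinol carbon)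
Conditions: CH2=CHMgBr, THF, −20 to 0 °C; aq. NH4Cl
Reagents that add atoms: vinylmagnesium bromide, C=C[Mg]Br
Why: Grignard 1,2-addition to the enone carbonyl, whose new tertiary carbinol centre forms as a mixture and is lost in step 10 while the C6' centre of 16 is not touched.

Step 10
Reactants: 17 (1E)-3-methyl-1-[(1R)-2,6,6-trimethylcyclohex-2-en-1-yl]penta-1,4-dien-3-ol
Product: 18 {(2E,4E)-3-methyl-5-[(1R)-2,6,6-trimethylcyclohex-2-en-1-yl]penta-2,4-dien-1-yl}triphenylphosphonium bromide
Conditions: PPh3·HBr, MeOH, 0 °C to rt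
Reagents that add atoms: triphenylphosphine hydrobromide, [Br-].[PH+](c1ccccc1)(c1ccccc1)c1ccccc1
Why: Phosphonium salt formation with allylic transposition (SN1' capture of the delocalised cation at its primary terminus), which should give the conjugated and thermodynamically preferred 9'E salt.

Step 11
Reactants: 18 {(2E,4E)-3-methyl-5-[(1R)-2,6,6-trimethylcyclohex-2-en-1-yl]penta-2,4-dien-1-yl}triphenylphosphonium bromide; 19 (2E,4E,6E)-2,7-dimethylocta-2,4,6-trienedial
Product: 21 (2E,4E,6E,8E,10E,12E)-2,7,11-trimethyl-13-[(1R)-2,6,6-trimethylcyclohex-2-en-1-yl]trideca-2,4,6,8,10,12-hexaenal, via ylide 20 (not isolated)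
Conditions: NaOMe, MeOH/CH2Cl2, 0 °C to rt, 19 (3 equiv); then heptane, 80 °C
Reagents that add atoms: none
Why: Wittig olefination of one aldehyde group of the symmetrical dialdehyde, used in excess to favour mono-olefination, with the E/Z mixture at the new C11'=C12' bond expected to equilibrate thermally to the all-E aldehyde.

Step 12
Reactants: 15 {(2E)-5-[(4R)-4-hydroxy-2,6,6-trimethylcyclohex-1-en-1-yl]-3-methylpent-2-en-4-yn-1-yl}triphenylphosphonium bromide; 21 (2E,4E,6E,8E,10E,12E)-2,7,11-trimethyl-13-[(1R)-2,6,6-trimethylcyclohex-2-en-1-yl]trideca-2,4,6,8,10,12-hexaenal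
Product: 23 crocoxanthin [(3R,6'R)-7,8-didehydro-β,ε-caroten-3-ol], via ylide 22 (not isolated)
Conditions: NaOMe, MeOH/CH2Cl2, 0 °C to rt, dark; all-E isomer by crystallisation
Reagents that add atoms: none
Why: Wittig olefination forming C11=C12, whose hindered 11Z isomer should relax to E under mild conditions, with the free hydroxyl group tolerated and no stereocentre touched.

Compound list
1 | (E)-pent-3-en-2-one | C/C=C/C(C)=O | starting material
2 | 2-methyl-1-nitroprop-1-ene | CC(C)=C[N+](=O)[O-] | starting material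
3 | dienamine: (S)-N-[(3E)-penta-1,3-dien-2-yl]-1-(6-methoxyquinolin-4-yl)-1-[(2S,4S,5R)-5-ethenylquinuclidin-2-yl]methanamine | C=C(N[C@@H](c1ccnc2ccc(OC)cc12)[C@@H]1C[C@@H]2CCN1C[C@@H]2C=C)/C=C/C | intermediate
4 | iminium nitronate: zwitterion of the (2E)-6,6-dimethyl-7-(aci-nitro)hept-2-en-4-iminium ion bearing the catalyst residue on nitrogen | C/C=C/C(CC(C)(C)C=[N+]([O-])[O-])=[NH+][C@@H](c1ccnc2ccc(OC)cc12)[C@@H]1C[C@@H]2CCN1C[C@@H]2C=C | intermediate
5 | (5R)-3,3,5-trimethyl-4-nitrocyclohexan-1-one (epimers at C4) | O=C1CC(C)(C)C([N+](=O)[O-])[C@H](C)C1 | intermediate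
6 | (1R,5R)-3,3,5-trimethyl-4-nitrocyclohexan-1-ol (epimers at C4) | O[C@H]1CC(C)(C)C([N+](=O)[O-])[C@H](C)C1 | intermediate
7 | tert-butyldimethyl{[(1R,5R)-3,3,5-trimethyl-4-nitrocyclohexyl]oxy}silane (epimers at C4) | CC(C)(C)[Si](C)(C)O[C@H]1CC(C)(C)C([N+](=O)[O-])[C@H](C)C1 | intermediate
8 | sodium nitronate of 7 | CC(C)(C)[Si](C)(C)O[C@H]1CC(C)(C)C(=[N+]([O-])[O-])[C@H](C)C1.[Na+] | intermediate
9 | (4R,6R)-4-[(tert-butyldimethylsilyl)oxy]-2,2,6-trimethylcyclohexan-1-one | CC(C)(C)[Si](C)(C)O[C@H]1CC(C)(C)C(=O)[C@H](C)C1 | intermediate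
10 | lithium (4R)-4-[(tert-butyldimethylsilyl)oxy]-2,6,6-trimethylcyclohex-1-en-1-olate | CC1=C([O-])C(C)(C)C[C@H](O[Si](C)(C)C(C)(C)C)C1.[Li+] | intermediate
11 | (4R)-4-[(tert-butyldimethylsilyl)oxy]-2,6,6-trimethylcyclohex-1-en-1-yl trifluoromethanesulfonate | CC1=C(OS(=O)(=O)C(F)(F)F)C(C)(C)C[C@H](O[Si](C)(C)C(C)(C)C)C1 | intermediate
12 | (2E)-3-methylpent-2-en-4-yn-1-ol | C#C/C(C)=C/CO | starting material
13 | (2E)-5-{(4R)-4-[(tert-butyldimethylsilyl)oxy]-2,6,6-trimethylcyclohex-1-en-1-yl}-3-methylpent-2-en-4-yn-1-ol | CC1=C(C#C/C(C)=C/CO)C(C)(C)C[C@H](O[Si](C)(C)C(C)(C)C)C1 | intermediate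
14 | (1R)-4-[(3E)-5-hydroxy-3-methylpent-3-en-1-yn-1-yl]-3,5,5-trimethylcyclohex-3-en-1-ol | CC1=C(C#C/C(C)=C/CO)C(C)(C)C[C@H](O)C1 | intermediate
15 | {(2E)-5-[(4R)-4-hydroxy-2,6,6-trimethylcyclohex-1-en-1-yl]-3-methylpent-2-en-4-yn-1-yl}triphenylphosphonium bromide | CC1=C(C#C/C(C)=C/C[P+](c2ccccc2)(c2ccccc2)c2ccccc2)C(C)(C)C[C@H](O)C1.[Br-] | intermediate
16 | (R)-α-ionone, (3E)-4-[(1R)-2,6,6-trimethylcyclohex-2-en-1-yl]but-3-en-2-one | CC1=CCCC(C)(C)[C@H]1/C=C/C(C)=O | starting material
17 | (1E)-3-methyl-1-[(1R)-2,6,6-trimethylcyclohex-2-en-1-yl]penta-1,4-dien-3-ol (epimers at C3) | CC1=CCCC(C)(C)[C@H]1/C=C/C(C)(O)C=C | intermediate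
18 | {(2E,4E)-3-methyl-5-[(1R)-2,6,6-trimethylcyclohex-2-en-1-yl]penta-2,4-dien-1-yl}triphenylphosphonium bromide | CC1=CCCC(C)(C)[C@H]1/C=C/C(C)=C/C[P+](c1ccccc1)(c1ccccc1)c1ccccc1.[Br-] | intermediate
19 | (2E,4E,6E)-2,7-dimethylocta-2,4,6-trienedial | O=C/C(C)=C/C=C/C=C(C)/C=O | starting material
20 | ylide of 18, {(2E,4E)-3-methyl-5-[(1R)-2,6,6-trimethylcyclohex-2-en-1-yl]penta-2,4-dien-1-ylidene}triphenylphosphorane | CC1=CCCC(C)(C)[C@H]1/C=C/C(C)=C/C=P(c1ccccc1)(c1ccccc1)c1ccccc1 | intermediate
21 | (2E,4E,6E,8E,10E,12E)-2,7,11-trimethyl-13-[(1R)-2,6,6-trimethylcyclohex-2-en-1-yl]trideca-2,4,6,8,10,12-hexaenal | CC1=CCCC(C)(C)[C@H]1/C=C/C(C)=C/C=C/C(C)=C/C=C/C=C(C)/C=O | intermediate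
22 | ylide of 15, {(2E)-5-[(4R)-4-hydroxy-2,6,6-trimethylcyclohex-1-en-1-yl]-3-methylpent-2-en-4-yn-1-ylidene}triphenylphosphorane | CC1=C(C#C/C(C)=C/C=P(c2ccccc2)(c2ccccc2)c2ccccc2)C(C)(C)C[C@H](O)C1 | intermediate
23 | crocoxanthin, (3R,6'R)-7,8-didehydro-β,ε-caroten-3-ol | CC1=CCCC(C)(C)[C@H]1/C=C/C(C)=C/C=C/C(C)=C/C=C/C=C(C)/C=C/C=C(\C)C#CC1=C(C)C[C@@H](O)CC1(C)C | target

Total step count: 12. Longest linear sequence: 9 steps (steps 1 to 8, then step 12); steps 9 to 11 build the second branch.

Steps most likely to fail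

1. Step 1. The dienamine may add too slowly to the fully substituted carbon of 2, the amine may deconjugate 2 to its allylic nitro isomer, and the ring closure may show poor facial discrimination, so that conversion or enantiomeric purity falls short. The fallback sets out from 1 and 2 and returns at 6. Soft enolisation of 1 (TBSOTf, Et3N, CH2Cl2, 0 °C) gives (E)-tert-butyldimethyl(penta-1,3-dien-2-yloxy)silane F1. Thermal Diels–Alder reaction of F1 with 2 (toluene, 110 °C, sealed tube) should give, with the silyloxy group para and the methyl group ortho to the nitro carbon, racemic tert-butyldimethyl[(3,5,5-trimethyl-4-nitrocyclohex-1-en-1-yl)oxy]silane F2. Dilute HCl in THF hydrolyses this to racemic 3,3,5-trimethyl-4-nitrocyclohexan-1-one F3, and reduction as in step 2 gives rac-(1R*,5R*)-3,3,5-trimethyl-4-nitrocyclohexan-1-ol F4. Lipase-catalysed kinetic resolution (Burkholderia cepacia lipase, vinyl acetate, MTBE, 30 °C) should, by the empirical rule for secondary alcohols, acylate the enantiomer with the R carbinol centre to (1R,5R)-3,3,5-trimethyl-4-nitrocyclohexyl acetate F5. F5 is separated from the unreacted (1S,5S) alcohol and methanolysed (K2CO3, MeOH) to 6.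

2. Step 4. Deprotonation at the nitro-bearing carbon, flanked by a quaternary and a tertiary carbon, may be slow or incomplete, and cleavage of the nitronate by ozone may stall or over-oxidise. The fallback sets out from 7 and returns at 9, unmasking the ketone reductively instead of oxidatively. SnCl2, PhSH and Et3N (MeCN, rt) should reduce the nitro group to (4R,6R)-4-[(tert-butyldimethylsilyl)oxy]-2,2,6-trimethylcyclohexan-1-one oxime F6. Buffered aqueous TiCl3 (NH4OAc, THF) should then cleave the N–O bond to (4R,6R)-4-[(tert-butyldimethylsilyl)oxy]-2,2,6-trimethylcyclohexan-1-imine F7, which hydrolyses in the same flask to 9.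

3. Step 12. The alkyne-conjugated allylic ylide 22 may lose the 9E geometry by rotation about the C9–C10 bond, and the new C11=C12 bond may not relax from Z to E without C9=C10 equilibrating as well. The fallback sets out from 13 and 21 and returns at 23, with the roles of the partners reversed so that C9=C10 is never part of an ylide. MnO2 (CH2Cl2, rt) oxidises 13 to (2E)-5-{(4R)-4-[(tert-butyldimethylsilyl)oxy]-2,6,6-trimethylcyclohex-1-en-1-yl}-3-methylpent-2-en-4-ynal F8. NaBH4 (MeOH, 0 °C) reduces 21 to (2E,4E,6E,8E,10E,12E)-2,7,11-trimethyl-13-[(1R)-2,6,6-trimethylcyclohex-2-en-1-yl]trideca-2,4,6,8,10,12-hexaen-1-ol F9, which PPh3·HBr (MeOH, rt) converts into the corresponding triphenylphosphonium bromide F10. NaOMe generates the corresponding ylide F11, whose Wittig reaction with F8 should give (3R,6'R)-3-[(tert-butyldimethylsilyl)oxy]-7,8-didehydro-β,ε-carotene F12. Bu4NF (THF) then liberates 23.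

Further compounds
F1 | step 1 | (E)-tert-butyldimethyl(penta-1,3-dien-2-yloxy)silane | C=C(O[Si](C)(C)C(C)(C)C)/C=C/C
F2 | step 1 | racemic tert-butyldimethyl[(3,5,5-trimethyl-4-nitrocyclohex-1-en-1-yl)oxy]silane | CC1C=C(O[Si](C)(C)C(C)(C)C)CC(C)(C)C1[N+](=O)[O-]
F3 | step 1 | racemic 3,3,5-trimethyl-4-nitrocyclohexan-1-one | CC1CC(=O)CC(C)(C)C1[N+](=O)[O-]
F4 | step 1 | rac-(1R*,5R*)-3,3,5-trimethyl-4-nitrocyclohexan-1-ol | CC1CC(O)CC(C)(C)C1[N+](=O)[O-]
F5 | step 1 | (1R,5R)-3,3,5-trimethyl-4-nitrocyclohexyl acetate | CC(=O)O[C@H]1CC(C)(C)C([N+](=O)[O-])[C@H](C)C1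
F6 | step 4 | (4R,6R)-4-[(tert-butyldimethylsilyl)oxy]-2,2,6-trimethylcyclohexan-1-one oxime | CC(C)(C)[Si](C)(C)O[C@H]1CC(C)(C)C(=NO)[C@H](C)C1
F7 | step 4 | (4R,6R)-4-[(tert-butyldimethylsilyl)oxy]-2,2,6-trimethylcyclohexan-1-imine | CC(C)(C)[Si](C)(C)O[C@H]1CC(C)(C)C(=N)[C@H](C)C1
F8 | step 12 | (2E)-5-{(4R)-4-[(tert-butyldimethylsilyl)oxy]-2,6,6-trimethylcyclohex-1-en-1-yl}-3-methylpent-2-en-4-ynal | CC1=C(C#C/C(C)=C/C=O)C(C)(C)C[C@H](O[Si](C)(C)C(C)(C)C)C1
F9 | step 12 | (2E,4E,6E,8E,10E,12E)-2,7,11-trimethyl-13-[(1R)-2,6,6-trimethylcyclohex-2-en-1-yl]trideca-2,4,6,8,10,12-hexaen-1-ol | CC1=CCCC(C)(C)[C@H]1/C=C/C(C)=C/C=C/C(C)=C/C=C/C=C(C)/CO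
F10 | step 12 | {(2E,4E,6E,8E,10E,12E)-2,7,11-trimethyl-13-[(1R)-2,6,6-trimethylcyclohex-2-en-1-yl]trideca-2,4,6,8,10,12-hexaen-1-yl}triphenylphosphonium bromide | CC1=CCCC(C)(C)[C@H]1/C=C/C(C)=C/C=C/C(C)=C/C=C/C=C(C)/C[P+](c1ccccc1)(c1ccccc1)c1ccccc1.[Br-]
F11 | step 12 | ylide of F10 | CC1=CCCC(C)(C)[C@H]1/C=C/C(C)=C/C=C/C(C)=C/C=C/C=C(C)/C=P(c1ccccc1)(c1ccccc1)c1ccccc1
F12 | step 12 | (3R,6'R)-3-[(tert-butyldimethylsilyl)oxy]-7,8-didehydro-β,ε-carotene | CC1=CCCC(C)(C)[C@H]1/C=C/C(C)=C/C=C/C(C)=C/C=C/C=C(C)/C=C/C=C(\C)C#CC1=C(C)C[C@@H](O[Si](C)(C)C(C)(C)C)CC1(C)C
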